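The route rests on disconnecting C8–C9 of the seven-membered ring C4–C5–C6–C7–C8–C9–C10 (longipinane numbering: C1 ketone, C7–C9 acyloxy carbons, C5 and C10 the one-carbon bridges of the cyclobutane). Both carbons are carbinol carbons of a cis-diol, so the bond is forged by reductive union of two electrophilic formyl carbons: a SmI2 pinacol cyclisation that closes the seven-membered ring and sets C8 and C9 in one operation under control of the C7 silyloxy centre. The precursor is a bicyclo[3.1.1]heptanol whose bridges C10 and C5 carry, syn across the cyclobutane, a formyl group and a CMe2–CH(OTBS)–CHO chain; the ketone is installed only afterwards.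

Key step: step 11

Remark on numbering: atom numbers in the text are those of the longipinane skeleton: C1 (C=O), C2=C3 (C3 bears CH3), C4 and C11 (cyclobutane CH bridgeheads), C5 (cyclobutane CH bearing C6), C6 (CMe2), C7, C8, C9 (acyloxy carbons), C10 (quaternary cyclobutane carbon bearing CH3).

Step 1
Reactants: 1 2-hydroxyethyl pivalate; 2 3-methylbuta-1,2-diene
Product: 3 (2S)-2-hydroxy-3,3-dimethylpent-4-en-1-yl pivalate
Conditions: [Ir(cod)Cl]2 (2.5 mol%), (R)-SEGPHOS (5 mol%), 4-chloro-3-nitrobenzoic acid (10 mol%), Cs2CO3 (20 mol%), THF, 60 °C, sealed tube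
Reagents that add atoms: 3-methylbuta-1,2-diene (2), CC(C)=C=C
Why: Krische iridium-catalysed transfer-hydrogenative tert-prenylation: the alcohol is dehydrogenated to the aldehyde in situ and the 1,1-dimethylallyl–iridium species adds through its substituted terminus in a chair transition state, so the C7 carbinol centre, the C6 gem-dimethyl carbon and a vinyl handle arise together, the (R)-ligand being chosen to give the (S)-carbinol.

Step 2
Reactants: 3 (2S)-2-hydroxy-3,3-dimethylpent-4-en-1-yl pivalate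
Product: 4 (2S)-2-[(tert-butyldimethylsilyl)oxy]-3,3-dimethylpent-4-en-1-yl pivalate
Conditions: TBSOTf, 2,6-lutidine, CH2Cl2, 0 °C
Reagents that add atoms: tert-butyldimethylsilyl triflate, CC(C)(C)[Si](C)(C)OS(=O)(=O)C(F)(F)F
Why: Standard silylation of a hindered secondary alcohol with the silyl triflate; the bulky silyl ether later steers the pinacol coupling.

Step 3
Reactants: 4 (2S)-2-[(tert-butyldimethylsilyl)oxy]-3,3-dimethylpent-4-en-1-yl pivalate
Product: 6 (2S)-2-[(tert-butyldimethylsilyl)oxy]-3,3-dimethyl-4-oxobutyl pivalate, via ozonide 5 (not isolated)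
Conditions: O3, CH2Cl2, −78 °C; then PPh3, −78 °C to rt
Reagents that add atoms: ozone, [O-][O+]=O
Why: Ozonolysis (Criegee cleavage) of the only alkene with reductive work-up should give the non-enolisable neopentyl aldehyde whose carbon becomes C5.

Step 4
Reactants: 6 (2S)-2-[(tert-butyldimethylsilyl)oxy]-3,3-dimethyl-4-oxobutyl pivalate; 7 allyl(diphenyl)phosphine oxide
Product: 8 (2S,4E)-2-[(tert-butyldimethylsilyl)oxy]-3,3-dimethylhepta-4,6-dien-1-yl pivalate
Conditions: n-BuLi, THF–HMPA, −78 °C to rt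
Reagents that add atoms: allyl(diphenyl)phosphine oxide (7), C=CCP(=O)(c1ccccc1)c1ccccc1
Why: Horner–Wittig olefination with the lithiated allylphosphine oxide in the presence of HMPA should give the (E)-1,3-diene directly by α-attack and syn-elimination of the adduct.

Step 5
Reactants: 8 (2S,4E)-2-[(tert-butyldimethylsilyl)oxy]-3,3-dimethylhepta-4,6-dien-1-yl pivalate; 9 (E)-pent-3-en-2-one
Product: 10 (2S)-3-[(1R,5R,6S)-6-acetyl-5-methylcyclohex-2-en-1-yl]-2-[(tert-butyldimethylsilyl)oxy]-3-methylbutyl pivalate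
Conditions: (R)-1-(2-methylphenyl)-3,3-diphenyltetrahydropyrrolo[1,2-c][1,3,2]oxazaborole protonated with HN(SO2CF3)2 (20 mol%), CH2Cl2, −78 to −20 °C
Reagents that add atoms: (E)-pent-3-en-2-one (9), C/C=C/C(C)=O
Why: Lewis-acid-catalysed Diels–Alder reaction: the 1-substituted diene gives the ortho regioisomer, the endo transition state places side chain and acetyl cis (C5/C4), the (E)-dienophile places acetyl and methyl trans, and the (R)-oxazaborolidinium is expected by the α-C–H···O binding model for enones to expose the Cα-Re face, which fixes C4 and C5, while the remote C7 centre only makes the minor facial isomer a separable diastereomer.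

Step 6
Reactants: 10 (2S)-3-[(1R,5R,6S)-6-acetyl-5-methylcyclohex-2-en-1-yl]-2-[(tert-butyldimethylsilyl)oxy]-3-methylbutyl pivalate; 11 p-toluenesulfonylmethyl isocyanide (TosMIC)
Product: 12 (2S)-2-[(tert-butyldimethylsilyl)oxy]-3-[(1R,5R,6S)-6-(1-cyanoethyl)-5-methylcyclohex-2-en-1-yl]-3-methylbutyl pivalate (both epimers at the nitrile-bearing carbon)
Conditions: TosMIC (slight excess over base), KOtBu, DME/t-BuOH, 0 °C to rt
Reagents that add atoms: TosMIC (11), Cc1ccc(cc1)S(=O)(=O)C[N+]#[C-]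
Why: van Leusen reductive cyanation turns the methyl ketone into the α-methyl nitrile (future C10 with its CH3 and C9) in one step, and keeping TosMIC in excess over KOtBu should protect the ketone α-stereocentre from epimerisation.

Step 7
Reactants: 12 (2S)-2-[(tert-butyldimethylsilyl)oxy]-3-[(1R,5R,6S)-6-(1-cyanoethyl)-5-methylcyclohex-2-en-1-yl]-3-methylbutyl pivalate
Product: 13 (2S)-2-[(tert-butyldimethylsilyl)oxy]-3-[(1R,2R,3R,4R,6S)-3-(1-cyanoethyl)-4-methyl-7-oxabicyclo[4.1.0]heptan-2-yl]-3-methylbutyl pivalate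
Conditions: mCPBA, NaHCO3, CH2Cl2, 0 °C
Reagents that add atoms: 3-chloroperbenzoic acid, OOC(=O)c1cccc(Cl)c1
Why: Prilezhaev epoxidation from the ring face opposite to the two cis substituents (allylic side chain and homoallylic cyanoethyl group) should give the epoxide trans to the cyanoethyl group, as needed for backside opening.

Step 8
Reactants: 13 (2S)-2-[(tert-butyldimethylsilyl)oxy]-3-[(1R,2R,3R,4R,6S)-3-(1-cyanoethyl)-4-methyl-7-oxabicyclo[4.1.0]heptan-2-yl]-3-methylbutyl pivalate
Product: 14 (2S)-2-[(tert-butyldimethylsilyl)oxy]-3-[(1R,2S,4R,5S,6R,7S)-6-cyano-2-hydroxy-4,6-dimethylbicyclo[3.1.1]heptan-7-yl]-3-methylbutyl pivalate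
Conditions: KN(SiMe3)2, toluene, 0 to 60 °C; then H2O
Reagents that add atoms: none
Why: Stork epoxynitrile cyclisation: the tertiary nitrile carbanion, axial and 1,3-syn to the oxirane carbon C11, opens the epoxide by backside 4-exo-tet attack (trans-diaxial opening) to form the cyclobutane and the C1 alkoxide, the small linear nitrile taking the place syn to the bulky C5 substituent so that C10 carries CH3 toward the three-carbon bridge.

Step 9
Reactants: 14 (2S)-2-[(tert-butyldimethylsilyl)oxy]-3-[(1R,2S,4R,5S,6R,7S)-6-cyano-2-hydroxy-4,6-dimethylbicyclo[3.1.1]heptan-7-yl]-3-methylbutyl pivalate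
Product: 16 (1R,2S,4R,5S,6R,7S)-7-[(3S)-3-[(tert-butyldimethylsilyl)oxy]-4-hydroxy-2-methylbutan-2-yl]-2-hydroxy-4,6-dimethylbicyclo[3.1.1]heptane-6-carbaldehyde, via aldimine 15 (not isolated)
Conditions: i-Bu2AlH (excess), CH2Cl2, −78 to 0 °C; then aq. KNaC4H4O6, then wet SiO2
Reagents that add atoms: water, O
Why: i-Bu2AlH adds once to the nitrile to give the N-aluminio aldimine, hydrolysed on work-up to the C9 aldehyde, and in the same operation cleaves the pivalate reductively to the primary alcohol.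

Step 10
Reactants: 16 (1R,2S,4R,5S,6R,7S)-7-[(3S)-3-[(tert-butyldimethylsilyl)oxy]-4-hydroxy-2-methylbutan-2-yl]-2-hydroxy-4,6-dimethylbicyclo[3.1.1]heptane-6-carbaldehyde
Product: 17 (1R,2S,4R,5S,6R,7S)-7-[(3S)-3-[(tert-butyldimethylsilyl)oxy]-2-methyl-4-oxobutan-2-yl]-2-hydroxy-4,6-dimethylbicyclo[3.1.1]heptane-6-carbaldehyde
Conditions: TEMPO (10 mol%), PhI(OAc)2, CH2Cl2, rt
Reagents that add atoms: none
Why: The oxoammonium oxidation (TEMPO/PhI(OAc)2) should oxidise the primary alcohol selectively over the hindered secondary C1 carbinol and give the α-silyloxy aldehyde without epimerisation.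

Step 11
Reactants: 17 (1R,2S,4R,5S,6R,7S)-7-[(3S)-3-[(tert-butyldimethylsilyl)oxy]-2-methyl-4-oxobutan-2-yl]-2-hydroxy-4,6-dimethylbicyclo[3.1.1]heptane-6-carbaldehyde
Product: 18 (1S,3R,4S,5S,7S,8S,9S,10R,11R)-7-[(tert-butyldimethylsilyl)oxy]longipinane-1,8,9-triol (8,9-diol cis and trans to the 7-silyloxy group)
Conditions: SmI2 (2.5 equiv), THF, −78 to −20 °C; then aq. NH4Cl
Reagents that add atoms: none
Why: Two SmI2 transfer one electron each to the two formyl groups, and the samarium-bound ketyl radical anions, held close because the C10 formyl group and the C5 side chain sit syn across the cyclobutane (reinforced by the C6 gem-dimethyl effect), combine at carbon to form C8–C9, the closest precedent being SmI2 pinacol cyclisations of α-alkoxy 1,ω-dialdehydes to cyclitols. The seven-membered ring C4–C5–C6–C7–C8–C9–C10 is closed by this ketyl–ketyl union, formally a 7-exo-trig closure onto the second carbonyl. The new stereocentres C8 and C9 should become cis because both oxygens are bridged by trivalent samarium in the coupling transition state, and both C–O bonds form anti to the bulky C7 silyloxy group (steric and dipole minimisation), so their absolute sense follows from C7. The step needs chemoselectivity for the aldehydes and an intact cyclobutane; both are secured by carrying C1 as a free alcohol (no ketone or enone to be reduced, and no radical-stabilising group to invite ring opening of the cyclobutylcarbinyl-type C9 ketyl) and by the low temperature.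

Step 12
Reactants: 18 (1S,3R,4S,5S,7S,8S,9S,10R,11R)-7-[(tert-butyldimethylsilyl)oxy]longipinane-1,8,9-triol
Product: 19 (1S,3R,4S,5S,7S,8S,9S,10R,11R)-7-[(tert-butyldimethylsilyl)oxy]-8,9-(isopropylidenedioxy)longipinan-1-ol
Conditions: Me2C(OMe)2, PPTS (cat.), CH2Cl2, rt
Reagents that add atoms: 2,2-dimethoxypropane, COC(C)(C)OC
Why: Acid-catalysed transketalisation should give the five-membered acetonide of the cis-8,9-diol and leave the isolated C1 hydroxyl free.

Step 13
Reactants: 19 (1S,3R,4S,5S,7S,8S,9S,10R,11R)-7-[(tert-butyldimethylsilyl)oxy]-8,9-(isopropylidenedioxy)longipinan-1-ol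
Product: 21 (4R,5S,7S,8S,9S,10R,11R)-7-[(tert-butyldimethylsilyl)oxy]-8,9-(isopropylidenedioxy)longipin-2-en-1-one, via saturated ketone 20 (not isolated)
Conditions: IBX (excess), 4-methoxypyridine N-oxide, DMSO, rt
Reagents that add atoms: none
Why: IBX oxidises the C1 carbinol to the ketone and, as its N-oxide complex, dehydrogenates it (Nicolaou dehydrogenation) toward C2–C3, the only enolisable side because the other α-carbon is the cyclobutane bridgehead C11, which also erases the C3 stereocentre.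

Step 14
Reactants: 21 (4R,5S,7S,8S,9S,10R,11R)-7-[(tert-butyldimethylsilyl)oxy]-8,9-(isopropylidenedioxy)longipin-2-en-1-one
Product: 22 (4R,5S,7S,8R,9S,10R,11R)-7,8,9-trihydroxylongipin-2-en-1-one
Conditions: HF (48% aq.), MeCN, rt to 40 °C
Reagents that add atoms: none
Why: Aqueous HF should remove the silyl ether and hydrolyse the acetonide in one operation, the enone and the cyclobutane being stable to acid.

Step 15
Reactants: 22 (4R,5S,7S,8R,9S,10R,11R)-7,8,9-trihydroxylongipin-2-en-1-one; 23 angelic acid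
Product: 24 (4R,5S,7S,8R,9S,10R,11R)-7,8,9-tris[(Z)-2-methylbut-2-enoyloxy]longipin-2-en-1-one (CNP0330079.1)
Conditions: angelic acid (excess), 2,4,6-trichlorobenzoyl chloride, Et3N, toluene, rt; then 22, 80 °C
Reagents that add atoms: angelic acid (23), C/C=C(/C)C(=O)O
Why: Yamaguchi-type esterification through the mixed anhydride without DMAP should acylate all three secondary hydroxyls and keep the (Z)-geometry of the angelate, since no nucleophilic catalyst is present to isomerise it to tiglate.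

Compound list
1 | 2-hydroxyethyl pivalate | CC(C)(C)C(=O)OCCO | starting material
2 | 3-methylbuta-1,2-diene | CC(C)=C=C | starting material
3 | (2S)-2-hydroxy-3,3-dimethylpent-4-en-1-yl pivalate | CC(C)(C)C(=O)OC[C@@H](O)C(C)(C)C=C | intermediate
4 | (2S)-2-[(tert-butyldimethylsilyl)oxy]-3,3-dimethylpent-4-en-1-yl pivalate | CC(C)(C)C(=O)OC[C@@H](O[Si](C)(C)C(C)(C)C)C(C)(C)C=C | intermediate
5 | ozonide (1,2,4-trioxolane) of 4, mixture at the trioxolane carbon | CC(C)(C)C(=O)OC[C@@H](O[Si](C)(C)C(C)(C)C)C(C)(C)C1OCOO1 | intermediate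
6 | (2S)-2-[(tert-butyldimethylsilyl)oxy]-3,3-dimethyl-4-oxobutyl pivalate | CC(C)(C)C(=O)OC[C@@H](O[Si](C)(C)C(C)(C)C)C(C)(C)C=O | intermediate
7 | allyl(diphenyl)phosphine oxide | C=CCP(=O)(c1ccccc1)c1ccccc1 | starting material
8 | (2S,4E)-2-[(tert-butyldimethylsilyl)oxy]-3,3-dimethylhepta-4,6-dien-1-yl pivalate | CC(C)(C)C(=O)OC[C@@H](O[Si](C)(C)C(C)(C)C)C(C)(C)/C=C/C=C | intermediate
9 | (E)-pent-3-en-2-one | C/C=C/C(C)=O | starting material
10 | (2S)-3-[(1R,5R,6S)-6-acetyl-5-methylcyclohex-2-en-1-yl]-2-[(tert-butyldimethylsilyl)oxy]-3-methylbutyl pivalate (side chain and acetyl cis, acetyl and methyl trans) | CC(C)(C)C(=O)OC[C@@H](O[Si](C)(C)C(C)(C)C)C(C)(C)[C@@H]1C=CC[C@@H](C)[C@@H]1C(C)=O | intermediate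
11 | p-toluenesulfonylmethyl isocyanide (TosMIC) | Cc1ccc(cc1)S(=O)(=O)C[N+]#[C-] | starting material
12 | (2S)-2-[(tert-butyldimethylsilyl)oxy]-3-[(1R,5R,6S)-6-(1-cyanoethyl)-5-methylcyclohex-2-en-1-yl]-3-methylbutyl pivalate, both epimers at the nitrile-bearing carbon | CC(C)(C)C(=O)OC[C@@H](O[Si](C)(C)C(C)(C)C)C(C)(C)[C@@H]1C=CC[C@@H](C)[C@@H]1C(C)C#N | intermediate
13 | (2S)-2-[(tert-butyldimethylsilyl)oxy]-3-[(1R,2R,3R,4R,6S)-3-(1-cyanoethyl)-4-methyl-7-oxabicyclo[4.1.0]heptan-2-yl]-3-methylbutyl pivalate (epoxide trans to both ring substituents) | CC(C)(C)C(=O)OC[C@@H](O[Si](C)(C)C(C)(C)C)C(C)(C)[C@@H]1[C@H]2O[C@H]2C[C@@H](C)[C@@H]1C(C)C#N | intermediate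
14 | (2S)-2-[(tert-butyldimethylsilyl)oxy]-3-[(1R,2S,4R,5S,6R,7S)-6-cyano-2-hydroxy-4,6-dimethylbicyclo[3.1.1]heptan-7-yl]-3-methylbutyl pivalate | CC(C)(C)C(=O)OC[C@@H](O[Si](C)(C)C(C)(C)C)C(C)(C)[C@@H]1[C@H]2[C@@H](O)C[C@@H](C)[C@@H]1[C@@]2(C)C#N | intermediate
15 | aldimine of 16 (CH=NH in place of CHO) | OC[C@@H](O[Si](C)(C)C(C)(C)C)C(C)(C)[C@@H]1[C@H]2[C@@H](O)C[C@@H](C)[C@@H]1[C@@]2(C)C=N | intermediate
16 | (1R,2S,4R,5S,6R,7S)-7-[(3S)-3-[(tert-butyldimethylsilyl)oxy]-4-hydroxy-2-methylbutan-2-yl]-2-hydroxy-4,6-dimethylbicyclo[3.1.1]heptane-6-carbaldehyde | OC[C@@H](O[Si](C)(C)C(C)(C)C)C(C)(C)[C@@H]1[C@H]2[C@@H](O)C[C@@H](C)[C@@H]1[C@@]2(C)C=O | intermediate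
17 | (1R,2S,4R,5S,6R,7S)-7-[(3S)-3-[(tert-butyldimethylsilyl)oxy]-2-methyl-4-oxobutan-2-yl]-2-hydroxy-4,6-dimethylbicyclo[3.1.1]heptane-6-carbaldehyde | O=C[C@@H](O[Si](C)(C)C(C)(C)C)C(C)(C)[C@@H]1[C@H]2[C@@H](O)C[C@@H](C)[C@@H]1[C@@]2(C)C=O | intermediate
18 | (1S,3R,4S,5S,7S,8S,9S,10R,11R)-7-[(tert-butyldimethylsilyl)oxy]longipinane-1,8,9-triol | O[C@@H]1[C@@H](O[Si](C)(C)C(C)(C)C)C(C)(C)[C@@H]2[C@H]3[C@@H](O)C[C@@H](C)[C@@H]2[C@@]3(C)[C@@H]1O | intermediate
19 | (1S,3R,4S,5S,7S,8S,9S,10R,11R)-7-[(tert-butyldimethylsilyl)oxy]-8,9-(isopropylidenedioxy)longipinan-1-ol | CC1(C)O[C@@H]2[C@@H](O[Si](C)(C)C(C)(C)C)C(C)(C)[C@@H]3[C@H]4[C@@H](O)C[C@@H](C)[C@@H]3[C@@]4(C)[C@@H]2O1 | intermediate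
20 | (3R,4S,5S,7S,8S,9S,10R,11R)-7-[(tert-butyldimethylsilyl)oxy]-8,9-(isopropylidenedioxy)longipinan-1-one | CC1(C)O[C@@H]2[C@@H](O[Si](C)(C)C(C)(C)C)C(C)(C)[C@@H]3[C@H]4C(=O)C[C@@H](C)[C@@H]3[C@@]4(C)[C@@H]2O1 | intermediate
21 | (4R,5S,7S,8S,9S,10R,11R)-7-[(tert-butyldimethylsilyl)oxy]-8,9-(isopropylidenedioxy)longipin-2-en-1-one | CC1(C)O[C@@H]2[C@@H](O[Si](C)(C)C(C)(C)C)C(C)(C)[C@@H]3[C@H]4C(=O)C=C(C)[C@@H]3[C@@]4(C)[C@@H]2O1 | intermediate
22 | (4R,5S,7S,8R,9S,10R,11R)-7,8,9-trihydroxylongipin-2-en-1-one | O[C@@H]1[C@@H](O)C(C)(C)[C@@H]2[C@H]3C(=O)C=C(C)[C@@H]2[C@@]3(C)[C@@H]1O | intermediate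
23 | angelic acid, (Z)-2-methylbut-2-enoic acid | C/C=C(/C)C(=O)O | starting material
24 | (4R,5S,7S,8R,9S,10R,11R)-7,8,9-tris[(Z)-2-methylbut-2-enoyloxy]longipin-2-en-1-one (CNP0330079.1) | C/C=C(/C)C(=O)O[C@@H]1[C@@H](OC(=O)/C(C)=C\C)C(C)(C)[C@@H]2[C@H]3C(=O)C=C(C)[C@@H]2[C@@]3(C)[C@@H]1OC(=O)/C(C)=C\C | target

Total step count: 15. Longest linear sequence: 15 steps (1 to 24).

Steps most likely to fail

Step 8 (cyclobutane closure). The nitrile carbanion may fail to reach the oxirane carbon against the strain of the 1,3-syn-disubstituted cyclobutane, or base-induced isomerisation of the epoxide to an allylic alcohol may outrun ring closure. The fallback replaces the epoxide by a cyclic sulfate and sets out from 12. Dihydroxylation of the ring alkene with OsO4 (cat.)/NMO from the same less hindered face should give the cis-diol F1. SOCl2/Et3N then gives the cyclic sulfite F2, and RuCl3 (cat.)/NaIO4 the cyclic sulfate F3, a much stronger electrophile than the oxirane. KN(SiMe3)2 closes the four-membered ring by the same backside attack to give the sulfate monoester F4, and hydrolysis (cat. H2SO4, H2O, THF) comes back to the route at 14.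

Step 5 (Diels–Alder reaction). Cycloaddition of the hindered diene to a β-substituted acyclic enone may be sluggish, and facial discrimination by the catalyst may be insufficient. The fallback uses auxiliary control and sets out from 8. Reaction with (R)-4-benzyl-3-[(E)-but-2-enoyl]-1,3-oxazolidin-2-one and Et2AlCl (CH2Cl2, −78 to −20 °C; chelated and more reactive dienophile, diene adding anti to the benzyl group) should give the imide F5. MeNH(OMe)·HCl/AlMe3 converts it into the Weinreb amide F6, and MeMgBr comes back to the route at 10.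

Step 11 (pinacol cyclisation). Facial control at the two ketyl carbons may be lost (trans-diol, or diol syn to the silyloxy group), or the aldehydes may simply be reduced without coupling. The fallback makes the same C8–C9 bond as an alkene and sets out from 17. Double Wittig methylenation (Ph3P=CH2, THF) gives the diene F7. Ring-closing metathesis with the second-generation Grubbs catalyst (toluene, 80 °C) closes the seven-membered ring as the cycloheptene F8. Dihydroxylation with OsO4 (cat.)/NMO, anti to the allylic silyloxy group, comes back to the route at 18.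

Further compounds
F1 | step 8 | (2S)-2-[(tert-butyldimethylsilyl)oxy]-3-[(1R,5R,6R)-6-(1-cyanoethyl)-2,3-cis-dihydroxy-5-methylcyclohexyl]-3-methylbutyl pivalate (diol trans to both ring substituents) | CC(C)(C)C(=O)OC[C@@H](O[Si](C)(C)C(C)(C)C)C(C)(C)[C@@H]1[C@@H](O)[C@@H](O)C[C@@H](C)[C@@H]1C(C)C#N
F2 | step 8 | cyclic sulfite of F1 | CC(C)(C)C(=O)OC[C@@H](O[Si](C)(C)C(C)(C)C)C(C)(C)[C@@H]1[C@H]2OS(=O)O[C@H]2C[C@@H](C)[C@@H]1C(C)C#N
F3 | step 8 | cyclic sulfate of F1 | CC(C)(C)C(=O)OC[C@@H](O[Si](C)(C)C(C)(C)C)C(C)(C)[C@@H]1[C@H]2OS(=O)(=O)O[C@H]2C[C@@H](C)[C@@H]1C(C)C#N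
F4 | step 8 | hydrogen sulfate ester of 14 at the ring carbinol | CC(C)(C)C(=O)OC[C@@H](O[Si](C)(C)C(C)(C)C)C(C)(C)[C@@H]1[C@H]2[C@@H](OS(=O)(=O)O)C[C@@H](C)[C@@H]1[C@@]2(C)C#N
F5 | step 5 | N-acyl oxazolidinone analogue of 10 [(R)-4-benzyl-2-oxo-1,3-oxazolidin-3-yl carbonyl in place of acetyl] | CC(C)(C)C(=O)OC[C@@H](O[Si](C)(C)C(C)(C)C)C(C)(C)[C@@H]1C=CC[C@@H](C)[C@@H]1C(=O)N2[C@H](Cc3ccccc3)COC2=O
F6 | step 5 | N-methoxy-N-methyl amide analogue of 10 | CC(C)(C)C(=O)OC[C@@H](O[Si](C)(C)C(C)(C)C)C(C)(C)[C@@H]1C=CC[C@@H](C)[C@@H]1C(=O)N(C)OC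
F7 | step 11 | bis-methylenation product of 17 (both formyl groups as vinyl groups) | C=C[C@@H](O[Si](C)(C)C(C)(C)C)C(C)(C)[C@@H]1[C@H]2[C@@H](O)C[C@@H](C)[C@@H]1[C@@]2(C)C=C
F8 | step 11 | 7-[(tert-butyldimethylsilyl)oxy]longipin-8-en-1-ol (C8=C9 cycloheptene) | C=1[C@@H](O[Si](C)(C)C(C)(C)C)C(C)(C)[C@@H]2[C@H]3[C@@H](O)C[C@@H](C)[C@@H]2[C@@]3(C)C=1
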